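## Structural features

The target is a bicyclic diterpenoid of the labdane type in the enantiomeric (ent) series. It is a trans-fused decalin (ring A = C1–C5 and C10, ring B = C5–C10) whose C9 carries a five-carbon chain ending in an (E)-trisubstituted allylic acetate (C13=C14, acetate on C15). Ring A holds an α-ketol (C2 ketone, equatorial C3 hydroxyl) between the gem-dimethyl carbon C4 and the C1 methylene on quaternary C10. Ring B holds the trisubstituted C7=C8 alkene with the C8 methyl. The four stereocentres are C3, C5, C10 and C9: C5/C10 form the ring fusion, C9 sits next to quaternary C10, and C3 is separated from C5 only by quaternary C4. The fragile groups are the ketol (enolisation toward C3 can transpose ketone and carbinol; base and air lead on to the diosphenol), the allylic acetate (solvolysis, saponification, ionisation by low-valent metals) and the C7=C8 alkene (migration to C8=C9 or capture of a C12 oxygen under acid). The real difficulty is the quaternary C10 trans to H-5 beside the gem-dimethyl C4, together with two ring carbonyls (C2, C8) that must later be told apart and a ring B alkene that must sit at C7. The key step exploits the fact that C4(Me2)–C5, the C8 carbonyl and the C9–C10(Me) unit are the gem-dimethylcyclobutane carbon, a bridgehead, the ketone and the enone carbons of verbenone. The bicycle therefore supplies ring B with C5 already set, and breaking its strained C4–C7 bond frees a tertiary C4 cation exactly where ring A must close by bonding to C3.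

## Logic of the disconnections

24 ⇒ 23 ⇒ 22. No skeletal bond is cut. The C3 hydroxyl is carried as a silyl ether and the C2 carbonyl as the secondary alcohol of 22, so the sensitive ketol exists only in 24. The forward steps must oxidise a hindered axial alcohol and remove a hindered silyl ether without touching the allylic acetate or the C7=C8 alkene.

22 ⇒ 21 ⇒ 19. C13–C16 and C14–C15 are cut: the trisubstituted alkene comes from a terminal alkyne by syn addition of methyl and metal followed by a one-carbon electrophile. The E geometry then follows from the mechanism and the chain shrinks to C11–C14. The forward step must place methyl on C13, tolerate the free C2 hydroxyl, and be followed by acetylation of the primary allylic hydroxyl only.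

19 ⇒ 18 ⇒ 17 ⇒ 16. C12–C13 is cut (displacement of a primary iodide by a two-carbon acetylide), and the iodide is traced through diol 17 to ester 16. The same hydride step that reduces the ester also reduces the C2 ketone, which is thereby protected for the strongly basic and Lewis-acidic chain steps. The chain is reduced to the two-carbon acetate arm. The forward steps need iodination of the primary hydroxyl only and a C2 hydroxyl that stays a spectator.

16 ⇒ 15 ⇒ 13. C8–C17 is cut: the methyl is put on by cross-coupling of the C7=C8 enol triflate, so the alkene position is fixed by the enolate regiochemistry and ring B returns to a ketone. The forward step must deprotonate C7 (not C9) of the C8 ketone and must leave the C2 ketone alone.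

13 ⇒ 12. No bond is cut; 12 is the C9 epimer. The arm can only be introduced on the face that later becomes axial, so the forward step is an equilibration, which must spare the silyloxy ketone in ring A.

12 ⇒ 10. C3–C4 is cut and, in the same retrosynthetic move, C4 is joined to C7 to restore the cyclobutane. Ring A disappears, C5 and C10 are traced to a pinane bicycle, and the C2/C3 oxygens appear as an enediol bis-silyl ether on a three-carbon arm. The forward step must break the cyclobutane bond and capture the resulting cation with carbon C3 in preference to every other outlet.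

10 ⇒ 9 ⇒ 8 ⇒ 7 ⇒ 6. Only C–O bonds are cut: the enol ether comes from an α-silyloxy ketone, and that from the terminal alkene of an allyl group. The forward sequence needs enolisation toward C3 (not C1) and no reaction at the ring ketone.

6 ⇒ 3 + 4. C9–C11 is cut (enolate alkylation). The ring ketone of 3 has a single enolisable position, so regiochemistry is not in question; the facial outcome is accepted and repaired later.

3 ⇒ 1 + 2. C1–C10 is cut (conjugate allylation of the enone). This makes the quaternary C10 in the first step; the forward reaction must add on the face away from the gem-dimethyl bridge.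

## Other disconnections considered

Alternative 1: The cut runs through C1–C10 and C4–C5, so ring A would come from a [4+2] addition of the 2-silyloxy diene A2 to the C5=C10 bond of quinone A3, whose two methyl groups become the C8 and C10 methyls.
- Forward step: a chiral cationic boron Lewis acid binds the unhindered quinone carbonyl (the future C6). The CH2 terminus of A2 bonds to C10 and the dimethylated terminus to C5. Mild base then epimerises C5 of the cis adduct to give the trans-fused enedione A1.
- In its favour: two ring bonds, the quaternary C10 and the absolute configuration are made in one catalytic operation from achiral materials, with either enantiomer available (the equal of a chiral-pool start). The reaction type is established, which is better than the chosen key step. The C2=C3 enol silane of A1 is placed for a Rubottom oxidation to the ketol, the equal of the chosen plan for ring A.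
- Against it here: the diene terminus that must bond to C5 is fully substituted, and its inward methyl disfavours the reactive s-cis conformer, so the cycloaddition is expected to be sluggish. Ring B of A1 is over-oxidised: the C6 carbonyl must be removed, and the C9 carbonyl must become a CH stereocentre bearing the whole chain without loss of the C7=C8 alkene.
- Comparison: the chosen plan has ring B at the right oxidation level from the start (one carbonyl, on C8) and brings in C11–C12 by plain enolate alkylation, but pays with an unprecedented key step. The alternative is shorter up to the bicycle and is expected to be longer from A1 to the target.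

Alternative 2: The cut is C9–C10. Ring A is made first from A6 as the cyclohexene A5, which carries silyl ethers on C2 and C3, the tetrasubstituted C5=C10 alkene and a β-keto ester chain on C5.
- Forward step: a protic Lewis acid protonates C5, and the enol carbon C9 of the keto ester adds to the C10 cation to give the trans-decalin A4.
- In its favour: cyclisation of a β-keto ester onto a cyclohexenyl cation is a well-tried reaction type for this ring system, so no step would lack precedent (better than the chosen plan). It sets C5, C10 and C9 together through a chair. The C8 ketone it leaves is the same handle for the C8 methyl and the ring B alkene (equal).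
- Against it here: the cation must form on a ring with two electron-withdrawing silyloxy groups, one β to the cationic carbon, which slows ionisation and opens elimination and silyl-loss channels. The absolute configuration of C5 and C10 depends on relay from C2/C3, whereas the chosen plan inherits C5 and sets C10 on a rigid bicycle. C2 and C3 leave the key step with the same protecting group, where the chosen key step delivers them as ketone and silyl ether. A4 has only C11 on C9, so five chain carbons remain to be added (possible convergently, the equal of the stepwise chain), and the alkene must be moved out of conjugation with the ester to C7=C8.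
- Comparison: A5 with its two oxygen stereocentres should need about as many steps as 10, so the overall count is expected to be similar.

Alternative 3: The cut is C6–C7. The cyclohexane A8 carries the C5 aldehyde (C6) and, on quaternary C10, the C9 methine with the complete protected chain and the C8 methyl ketone.
- Forward step: base forms the methyl-ketone enolate (C7), which adds to the aldehyde; loss of water gives the 6-en-8-one A7, with C5 and C9 settling under equilibrating conditions.
- In its favour: the aldol condensation is among the most dependable ring closures (better than the chosen key step on precedent). The chain is complete before the ring closes, so no chain-building follows the key step (better in convergence and in step economy after the key step). C5 and C9 are under thermodynamic control, as C9 and C3 are in the chosen plan (equal).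
- Against it here: the key step makes no quaternary centre, so the hard part — C10 with its methyl, its branched C9 substituent and the neighbouring C4 and C5, in the right absolute configuration — must be solved in the synthesis of A8, which is expected to be long. A7 then needs methyl addition at C8 with reductive transposition, or a reduction and enol-triflate sequence, to reach the 8-methyl-7-ene. C2/C3 again carry identical silyl ethers.
- Comparison: the chosen plan closes the ring next to a quaternary centre that is already fixed in a bicycle, at the cost of building the chain afterwards.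

Key step: step 7

Remarks on the chemistry (assumptions and corrections):
- Labdane numbering is used for all intermediates, including the bicyclic ones.
- The target is an ent-labdane; C5 of (1S,5S)-verbenone becomes C5 of 24 without being touched, and the verbenone is assumed to be used enantiomerically pure.
- The C9 arm of the key-step precursor is drawn on the face away from the gem-dimethyl bridge, the only face an electrophile can reach. This is the C9 epimer of the arrangement that maps directly onto the target, and it is corrected in step 8.
- In the decalin dione the hindered carbonyl is C2 (any tetrahedral adduct has an oxygen syn-axial to the C10 methyl and the axial C4 methyl). No C2 ketal is planned; the carbonyls are told apart by kinetic enolisation at C7, and C2 is protected by reduction.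
- Both silyl groups of the enediol are tert-butyldimethylsilyl (TBS), so the precursor can be purified and made with one reagent; the O2 silyl group is the one lost in the key step.

## Route

Step 1
Reactants: 1 (1S,5S)-(−)-verbenone; 2 allyltrimethylsilane
Product: 3 (1S,4S,5S)-4-allyl-4,6,6-trimethylbicyclo[3.1.1]heptan-2-one
Conditions: TiCl4 (1.1 equiv), CH2Cl2, −78 °C; then H2O
Reagents that add atoms: none
Why: Hosomi–Sakurai conjugate allylation of a β,β-disubstituted enone; the allylsilane reaches C10 from the methylene-bridge face, away from the syn methyl of the gem-dimethyl bridge, so the new quaternary centre has its methyl syn and its allyl group anti to that bridge. The adduct rests as its titanium enolate until the quench, so the cyclobutyl ketone is not exposed to the Lewis acid.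

Step 2
Reactants: 3 (1S,4S,5S)-4-allyl-4,6,6-trimethylbicyclo[3.1.1]heptan-2-one; 4 methyl bromoacetate
Product: 6 methyl 2-[4-allyl-4,6,6-trimethyl-2-oxobicyclo[3.1.1]heptan-3-yl]acetate (C9 arm anti to the gem-dimethyl bridge), via lithium enolate 5 (not isolated)
Conditions: LiN(iPr)2, THF, −78 °C; then 4, DMPU, −78 → −20 °C
Reagents that add atoms: none
Why: Ketone enolate alkylation; the bridgehead C7–H cannot enolise, so only C9 is deprotonated, and the reactive α-halo ester enters from the methylene-bridge face because the other face is covered by the syn methyl of the bridge and the C10 methyl. The C9 configuration so formed (arm cis to the allyl group) is provisional and is corrected in step 8.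

Step 3
Reactants: 6 methyl 2-[4-allyl-4,6,6-trimethyl-2-oxobicyclo[3.1.1]heptan-3-yl]acetate
Product: 7 methyl 2-[4-(2,3-dihydroxypropyl)-4,6,6-trimethyl-2-oxobicyclo[3.1.1]heptan-3-yl]acetate (both carbinol epimers)
Conditions: OsO4 (2 mol%), N-methylmorpholine N-oxide, acetone/H2O, rt
Reagents that add atoms: N-methylmorpholine N-oxide, C[N+]1([O-])CCOCC1; water, O
Why: Catalytic osmium dihydroxylation of the only alkene present; the new carbinol centre forms as both epimers, which does not matter because it becomes the C2 carbonyl in step 5.

Step 4
Reactants: 7 methyl 2-[4-(2,3-dihydroxypropyl)-4,6,6-trimethyl-2-oxobicyclo[3.1.1]heptan-3-yl]acetate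
Product: 8 methyl 2-{4-[3-(tert-butyldimethylsilyloxy)-2-hydroxypropyl]-4,6,6-trimethyl-2-oxobicyclo[3.1.1]heptan-3-yl}acetate
Conditions: TBSCl, imidazole, CH2Cl2, 0 °C
Reagents that add atoms: tert-butyldimethylsilyl chloride, CC(C)(C)[Si](C)(C)Cl
Why: Silylation of a primary hydroxyl in preference to the neighbouring secondary one on steric grounds; any hemiketal between the diol and the C8 ketone is in equilibrium with the open form and is drained by the silylation.

Step 5
Reactants: 8 methyl 2-{4-[3-(tert-butyldimethylsilyloxy)-2-hydroxypropyl]-4,6,6-trimethyl-2-oxobicyclo[3.1.1]heptan-3-yl}acetate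
Product: 9 methyl 2-{4-[3-(tert-butyldimethylsilyloxy)-2-oxopropyl]-4,6,6-trimethyl-2-oxobicyclo[3.1.1]heptan-3-yl}acetate
Conditions: Dess–Martin periodinane, CH2Cl2, rt
Reagents that add atoms: none
Why: Dess–Martin oxidation of the secondary alcohol to the C2 ketone under near-neutral conditions that leave the silyl ether, the ester and the cyclobutyl ketone untouched.

Step 6
Reactants: 9 methyl 2-{4-[3-(tert-butyldimethylsilyloxy)-2-oxopropyl]-4,6,6-trimethyl-2-oxobicyclo[3.1.1]heptan-3-yl}acetate
Product: 10 methyl 2-{4-[(Z)-2,3-bis(tert-butyldimethylsilyloxy)prop-2-en-1-yl]-4,6,6-trimethyl-2-oxobicyclo[3.1.1]heptan-3-yl}acetate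
Conditions: TBSOTf (1.2 equiv), Et3N, CH2Cl2, −78 → 0 °C
Reagents that add atoms: tert-butyldimethylsilyl trifluoromethanesulfonate, CC(C)(C)[Si](C)(C)OS(=O)(=O)C(F)(F)F
Why: Soft enolisation (silyl triflate and amine) of the side-arm ketone toward C3, since C1 is neopentylic and the 1,2-dioxygenated alkene is the more stable enol ether; the Z isomer (oxygens cis) is expected because it avoids allylic strain between the C3 substituent and C1. The ring ketone should not compete because its only enolisable hydrogen (C9–H) lies under the gem-dimethyl bridge next to quaternary C10.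

Step 7
Reactants: 10 methyl 2-{4-[(Z)-2,3-bis(tert-butyldimethylsilyloxy)prop-2-en-1-yl]-4,6,6-trimethyl-2-oxobicyclo[3.1.1]heptan-3-yl}acetate
Product: 12 methyl 3-(tert-butyldimethylsilyloxy)-2,8-dioxo-13,14,15,16,17-pentanor-ent-labdan-12-oate as its 9-epimer (C9 arm axial), via ring-opened C4 cation 11 (not isolated)
Conditions: TiCl4 (2.2 equiv), CH2Cl2, −78 → −30 °C; then H2O
Reagents that add atoms: none
Why: Proposed new method: TiCl4 on the C8 carbonyl polarises the flanking C4–C7 cyclobutane bond, which overlaps with the carbonyl π system, and heterolysis (driven by release of ring strain and of the methyl–methyl compression across the bicycle) gives the C7=C8 titanium enolate and the tertiary C4 cation 11; ring B relaxes to a chair with the cationic substituent on C5 and the enol-silane arm on C10 both equatorial, the enol carbon C3 adds to C4, and the resulting C2 silyloxycarbenium ion gives up its silyl group to chloride. The closest known reaction types are the Lewis-acid opening of 4-aryl pinane-type cyclobutyl ketones, in which a phenol oxygen captures the same kind of tertiary cation to close a trans-fused pyran, and the Lewis-acid tert-alkylation of silyl enol ethers by tertiary chlorides; joining the two with a carbon nucleophile in one operation has no direct precedent. Ring A closes in the 6-(enolendo) mode onto a cationic carbon, that is 6-endo with respect to the enol double bond, the ordinary mode of cation–olefin cyclisation, through a chair-like six-membered transition state. The ring fusion can only be trans, because C1 and C4 were placed trans on ring B by the anti allylation of step 1 and C5 is never touched. The new C3 centre follows from the Z enol geometry: the C3 oxygen, cis to the C2 oxygen, stays near the plane of the developing carbonyl and so ends equatorial when C4 bonds perpendicular to the enol plane, and the centre is in any case epimerisable next to the C2 carbonyl. The step needs carbon capture of the cation to win over proton loss and over direct aldol addition of the enol silane to the activated C8 carbonyl; chloride capture at C4 is reversible under TiCl4 and returns the cation, the aldol would build a congested bicyclo[3.3.1]nonane across the bicycle and is reversible, whereas the fragmentation is not. Attack through C3 and not C2 is favoured by the better-stabilised ketone-type oxocarbenium ion at C2 and by six- over five-membered closure onto a fully substituted carbon.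

Step 8
Reactants: 12 methyl 3-(tert-butyldimethylsilyloxy)-2,8-dioxo-13,14,15,16,17-pentanor-ent-labdan-12-oate, 9-epimer
Product: 13 methyl 3-(tert-butyldimethylsilyloxy)-2,8-dioxo-13,14,15,16,17-pentanor-ent-labdan-12-oate (C9 arm equatorial, cis to the C10 methyl)
Conditions: TsOH·H2O (10 mol%), PhMe, 50 °C
Reagents that add atoms: none
Why: Acid-catalysed enolisation of the C8 ketone toward C9 equilibrates the arm to the equatorial position, which removes its syn-axial contacts with H-1, H-5 and H-7; C3 is under the same thermodynamic control and is expected to stay equatorial. Acid is preferred to base so that no enolate forms that could shift the C3 silyl group to O2 or condense with the ester.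

Step 9
Reactants: 13 methyl 3-(tert-butyldimethylsilyloxy)-2,8-dioxo-13,14,15,16,17-pentanor-ent-labdan-12-oate
Product: 15 methyl 3-(tert-butyldimethylsilyloxy)-2-oxo-8-(trifluoromethylsulfonyloxy)-13,14,15,16,17-pentanor-ent-labd-7-en-12-oate, via potassium enolate 14 (not isolated)
Conditions: KN(SiMe3)2 (1.05 equiv), THF, −78 °C; then N-(5-chloropyridin-2-yl)triflimide, −78 °C
Reagents that add atoms: N-(5-chloropyridin-2-yl)-1,1,1-trifluoro-N-(trifluoromethylsulfonyl)methanesulfonamide, FC(F)(F)S(=O)(=O)N(c1ccc(Cl)cn1)S(=O)(=O)C(F)(F)F
Why: Kinetic deprotonation with a bulky amide base and O-triflation of the enolate; C7 is the only unhindered α-methylene in the molecule, since C9 is a methine beside quaternary C10 and both α-carbons of the C2 ketone are neopentylic (C3 also bears the silyloxy group). The ester is far less acidic, and the triflating agent reacts at −78 °C before the enolate can equilibrate.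

Step 10
Reactants: 15 methyl 3-(tert-butyldimethylsilyloxy)-2-oxo-8-(trifluoromethylsulfonyloxy)-13,14,15,16,17-pentanor-ent-labd-7-en-12-oate
Product: 16 methyl 3-(tert-butyldimethylsilyloxy)-2-oxo-13,14,15,16-tetranor-ent-labd-7-en-12-oate
Conditions: MeZnCl, Pd(PPh3)4 (5 mol%), THF, 50 °C
Reagents that add atoms: methylzinc chloride, C[Zn]Cl
Why: Negishi coupling of an alkenyl triflate with a methylzinc reagent under zerovalent palladium catalysis; the organozinc adds neither to the hindered C2 ketone nor to the ester, and the double bond stays where the triflate fixed it.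

Step 11
Reactants: 16 methyl 3-(tert-butyldimethylsilyloxy)-2-oxo-13,14,15,16-tetranor-ent-labd-7-en-12-oate
Product: 17 3-(tert-butyldimethylsilyloxy)-13,14,15,16-tetranor-ent-labd-7-ene-2,12-diol (C2 hydroxyl axial)
Conditions: LiAlH4, THF, 0 °C
Reagents that add atoms: none
Why: Hydride reduction of the ester to the C12 alcohol and of the C2 ketone in one operation, which protects C2 for the chain-building steps; hydride should add to C2 on the face opposite the two axial methyl groups (C10 and C4) to give the axial alcohol, and either epimer converges in step 16.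

Step 12
Reactants: 17 3-(tert-butyldimethylsilyloxy)-13,14,15,16-tetranor-ent-labd-7-ene-2,12-diol
Product: 18 12-iodo-3-(tert-butyldimethylsilyloxy)-13,14,15,16-tetranor-ent-labd-7-en-2-ol
Conditions: PPh3, I2, imidazole, CH2Cl2, 0 °C
Reagents that add atoms: iodine, II
Why: Appel iodination of the primary alcohol; the axial C2 hydroxyl, flanked by two syn-axial methyl groups and the C3 silyl ether, should not react, and premixing phosphine, iodine and imidazole leaves no free iodine or acid for the C7=C8 alkene.

Step 13
Reactants: 18 12-iodo-3-(tert-butyldimethylsilyloxy)-13,14,15,16-tetranor-ent-labd-7-en-2-ol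
Product: 19 3-(tert-butyldimethylsilyloxy)-15,16-dinor-ent-labd-7-en-13-yn-2-ol
Conditions: LiC≡CH·H2NCH2CH2NH2 (4 equiv), DMSO, rt
Reagents that add atoms: lithium acetylide (ethylenediamine complex), [Li+].[C-]#C
Why: SN2 displacement of an unhindered primary iodide by acetylide in a dipolar aprotic solvent; one equivalent is spent on the C2 hydroxyl, whose hindered alkoxide is a poor nucleophile and a poor acceptor for the C3 silyl group.

Step 14
Reactants: 19 3-(tert-butyldimethylsilyloxy)-15,16-dinor-ent-labd-7-en-13-yn-2-ol
Product: 21 3-(tert-butyldimethylsilyloxy)-ent-labda-7,13E-diene-2,15-diol, via alkenylalane 20 (not isolated)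
Conditions: Me3Al (4 equiv), Cp2ZrCl2 (0.3 equiv), CH2Cl2, 0 °C → rt; then n-BuLi, (CH2O)n, THF, −78 °C → rt
Reagents that add atoms: trimethylaluminium, C[Al](C)C; formaldehyde (as paraformaldehyde), C=O
Why: Zirconium-catalysed carboalumination of the terminal alkyne adds methyl to C13 and aluminium to C14 on the same side; the alkenylalane, activated as its aluminate, adds to formaldehyde with retention, which gives the E allylic alcohol. The C2 hydroxyl is masked in the flask as its aluminium alkoxide, and the trisubstituted ring alkene is inert to the reagent.

Step 15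
Reactants: 21 3-(tert-butyldimethylsilyloxy)-ent-labda-7,13E-diene-2,15-diol
Product: 22 15-acetoxy-3-(tert-butyldimethylsilyloxy)-ent-labda-7,13E-dien-2-ol
Conditions: Ac2O (1.2 equiv), pyridine, CH2Cl2, 0 °C
Reagents that add atoms: acetic anhydride, CC(=O)OC(C)=O
Why: Acylation of the primary allylic alcohol; the axial C2 hydroxyl with its two syn-axial methyl groups should be far slower without an acyl-transfer catalyst.

Step 16
Reactants: 22 15-acetoxy-3-(tert-butyldimethylsilyloxy)-ent-labda-7,13E-dien-2-ol
Product: 23 15-acetoxy-3-(tert-butyldimethylsilyloxy)-ent-labda-7,13E-dien-2-one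
Conditions: Dess–Martin periodinane, CH2Cl2, rt
Reagents that add atoms: none
Why: Dess–Martin oxidation returns the C2 ketone; strained axial alcohols oxidise readily, and the allylic acetate, both alkenes and the silyl ether are inert to the reagent.

Step 17
Reactants: 23 15-acetoxy-3-(tert-butyldimethylsilyloxy)-ent-labda-7,13E-dien-2-one
Product: 24 (2E)-5-[(1R,4aS,6S,8aS)-6-hydroxy-2,5,5,8a-tetramethyl-7-oxo-1,4,4a,5,6,7,8,8a-octahydronaphthalen-1-yl]-3-methylpent-2-en-1-yl acetate (CNP0164008.1)
Conditions: HF·pyridine, THF, 0 °C → rt
Reagents that add atoms: none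
Why: Fluoride-assisted cleavage of the silyl ether under mildly acidic, non-basic conditions, chosen so that the ketol is neither transposed nor oxidised and the acetate is not cleaved; C3 keeps the equatorial configuration set in steps 7 and 8.

## Compound list

1 | (1S,5S)-(−)-verbenone, (1S,5S)-4,6,6-trimethylbicyclo[3.1.1]hept-3-en-2-one | CC1=CC(=O)[C@H]2C[C@@H]1C2(C)C | starting material
2 | allyltrimethylsilane | C=CC[Si](C)(C)C | starting material
3 | (1S,4S,5S)-4-allyl-4,6,6-trimethylbicyclo[3.1.1]heptan-2-one (allyl anti to the gem-dimethyl bridge) | C=CC[C@@]1(C)CC(=O)[C@H]2C[C@@H]1C2(C)C | intermediate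
4 | methyl bromoacetate | COC(=O)CBr | starting material
5 | lithium enolate of 3 (C8–C9 enolate) | C=CC[C@@]1(C)C=C([O-])[C@H]2C[C@@H]1C2(C)C.[Li+] | intermediate (not isolated)
6 | methyl 2-[4-allyl-4,6,6-trimethyl-2-oxobicyclo[3.1.1]heptan-3-yl]acetate, C9 arm and C10 allyl both anti to the gem-dimethyl bridge, bridgeheads as in 1 | COC(=O)C[C@H]1C(=O)[C@H]2C[C@H](C2(C)C)[C@@]1(C)CC=C | intermediate
7 | methyl 2-[4-(2,3-dihydroxypropyl)-4,6,6-trimethyl-2-oxobicyclo[3.1.1]heptan-3-yl]acetate, both epimers at the new carbinol, ring stereocentres as in 6 | COC(=O)C[C@H]1C(=O)[C@H]2C[C@H](C2(C)C)[C@@]1(C)CC(O)CO | intermediate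
8 | methyl 2-{4-[3-(tert-butyldimethylsilyloxy)-2-hydroxypropyl]-4,6,6-trimethyl-2-oxobicyclo[3.1.1]heptan-3-yl}acetate, both carbinol epimers | COC(=O)C[C@H]1C(=O)[C@H]2C[C@H](C2(C)C)[C@@]1(C)CC(O)CO[Si](C)(C)C(C)(C)C | intermediate
9 | methyl 2-{4-[3-(tert-butyldimethylsilyloxy)-2-oxopropyl]-4,6,6-trimethyl-2-oxobicyclo[3.1.1]heptan-3-yl}acetate | COC(=O)C[C@H]1C(=O)[C@H]2C[C@H](C2(C)C)[C@@]1(C)CC(=O)CO[Si](C)(C)C(C)(C)C | intermediate
10 | methyl 2-{4-[(Z)-2,3-bis(tert-butyldimethylsilyloxy)prop-2-en-1-yl]-4,6,6-trimethyl-2-oxobicyclo[3.1.1]heptan-3-yl}acetate (key-step precursor) | COC(=O)C[C@H]1C(=O)[C@H]2C[C@H](C2(C)C)[C@@]1(C)C/C(O[Si](C)(C)C(C)(C)C)=C/O[Si](C)(C)C(C)(C)C | intermediate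
11 | ring-opened zwitterion: C7=C8 tetrachlorotitanate enolate of the cyclohexane with the tertiary C4 cation on C5 and the enediol arm on C10 | COC(=O)C[C@H]1C(O[Ti-](Cl)(Cl)(Cl)Cl)=CC[C@H]([C+](C)C)[C@@]1(C)C/C(O[Si](C)(C)C(C)(C)C)=C/O[Si](C)(C)C(C)(C)C | intermediate (not isolated)
12 | methyl 3-(tert-butyldimethylsilyloxy)-2,8-dioxo-13,14,15,16,17-pentanor-ent-labdan-12-oate, 9-epimer (trans-decalin, C3 silyl ether equatorial and cis to the C10 methyl, C9 arm axial) | COC(=O)C[C@H]1C(=O)CC[C@@H]2C(C)(C)[C@H](O[Si](C)(C)C(C)(C)C)C(=O)C[C@@]12C | intermediate
13 | methyl 3-(tert-butyldimethylsilyloxy)-2,8-dioxo-13,14,15,16,17-pentanor-ent-labdan-12-oate (trans-decalin, C3 silyl ether and C9 arm both equatorial and cis to the C10 methyl) | COC(=O)C[C@@H]1C(=O)CC[C@@H]2C(C)(C)[C@H](O[Si](C)(C)C(C)(C)C)C(=O)C[C@@]12C | intermediate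
14 | potassium C7=C8 enolate of 13 | COC(=O)C[C@@H]1C([O-])=CC[C@@H]2C(C)(C)[C@H](O[Si](C)(C)C(C)(C)C)C(=O)C[C@@]12C.[K+] | intermediate (not isolated)
15 | methyl 3-(tert-butyldimethylsilyloxy)-2-oxo-8-(trifluoromethylsulfonyloxy)-13,14,15,16,17-pentanor-ent-labd-7-en-12-oate | COC(=O)C[C@@H]1C(OS(=O)(=O)C(F)(F)F)=CC[C@@H]2C(C)(C)[C@H](O[Si](C)(C)C(C)(C)C)C(=O)C[C@@]12C | intermediate
16 | methyl 3-(tert-butyldimethylsilyloxy)-2-oxo-13,14,15,16-tetranor-ent-labd-7-en-12-oate | COC(=O)C[C@@H]1C(C)=CC[C@@H]2C(C)(C)[C@H](O[Si](C)(C)C(C)(C)C)C(=O)C[C@@]12C | intermediate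
17 | 3-(tert-butyldimethylsilyloxy)-13,14,15,16-tetranor-ent-labd-7-ene-2,12-diol (C2 hydroxyl axial, cis to the C3 oxygen and the C10 methyl) | OCC[C@@H]1C(C)=CC[C@@H]2C(C)(C)[C@H](O[Si](C)(C)C(C)(C)C)[C@H](O)C[C@@]12C | intermediate
18 | 12-iodo-3-(tert-butyldimethylsilyloxy)-13,14,15,16-tetranor-ent-labd-7-en-2-ol | ICC[C@@H]1C(C)=CC[C@@H]2C(C)(C)[C@H](O[Si](C)(C)C(C)(C)C)[C@H](O)C[C@@]12C | intermediate
19 | 3-(tert-butyldimethylsilyloxy)-15,16-dinor-ent-labd-7-en-13-yn-2-ol | C#CCC[C@@H]1C(C)=CC[C@@H]2C(C)(C)[C@H](O[Si](C)(C)C(C)(C)C)[C@H](O)C[C@@]12C | intermediate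
20 | (E)-alkenyl(dimethyl)alane from 19 (Al on C14, new methyl on C13, C2 oxygen as dimethylaluminium alkoxide) | C[Al](C)/C=C(\C)CC[C@@H]1C(C)=CC[C@@H]2C(C)(C)[C@H](O[Si](C)(C)C(C)(C)C)[C@H](O[Al](C)C)C[C@@]12C | intermediate (not isolated)
21 | 3-(tert-butyldimethylsilyloxy)-ent-labda-7,13E-diene-2,15-diol | OC/C=C(\C)CC[C@@H]1C(C)=CC[C@@H]2C(C)(C)[C@H](O[Si](C)(C)C(C)(C)C)[C@H](O)C[C@@]12C | intermediate
22 | 15-acetoxy-3-(tert-butyldimethylsilyloxy)-ent-labda-7,13E-dien-2-ol | CC(=O)OC/C=C(\C)CC[C@@H]1C(C)=CC[C@@H]2C(C)(C)[C@H](O[Si](C)(C)C(C)(C)C)[C@H](O)C[C@@]12C | intermediate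
23 | 15-acetoxy-3-(tert-butyldimethylsilyloxy)-ent-labda-7,13E-dien-2-one | CC(=O)OC/C=C(\C)CC[C@@H]1C(C)=CC[C@@H]2C(C)(C)[C@H](O[Si](C)(C)C(C)(C)C)C(=O)C[C@@]12C | intermediate
24 | (2E)-5-[(1R,4aS,6S,8aS)-6-hydroxy-2,5,5,8a-tetramethyl-7-oxo-1,4,4a,5,6,7,8,8a-octahydronaphthalen-1-yl]-3-methylpent-2-en-1-yl acetate (15-acetoxy-3-hydroxy-ent-labda-7,13E-dien-2-one) | CC(=O)OC/C=C(\C)CC[C@@H]1C(C)=CC[C@@H]2C(C)(C)[C@H](O)C(=O)C[C@@]12C | target

## Step count and least certain steps

Total: 17 steps. Longest linear sequence: 17 steps (the route is linear from 1).

**Step 7 (key step).** Three processes may defeat it: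
- loss of a proton from the C4 cation, with the hydrogen chloride so released stripping the enol silane before it can bond;
- direct aldol addition of the enol silane to the activated C8 carbonyl before the cyclobutane bond breaks;
- slow ring opening at the temperatures the enol silane tolerates.

Fallback with known reaction types, from 9 back to 12: 9 is opened with TiCl4 in CH2Cl2 without a carbon nucleophile (the acid opening of pinane-type cyclobutyl ketones). The cation is collected as methyl 2-[(cyclohexyl) 3-(2-chloropropan-2-yl)-2-methyl-6-oxo-2-(3-silyloxy-2-oxopropyl)]acetate, the ring-opened tertiary chloride F1; material that has lost a proton is returned to F1 with dry HCl. Soft enolisation of F1 with excess TBSOTf/Et3N gives the tris-silyl compound F2, the side-arm (Z)-enediol bis-silyl ether with the ring ketone also silylated (drawn as the C7=C8 enol ether; a C8=C9 isomer would serve equally). TiCl4 at −78 °C then ionises the tertiary chloride for an intramolecular tert-alkylation of the enol silane at C3, and aqueous work-up hydrolyses the ring enol ether to give 12.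

**Step 9.** Deprotonation may not be confined to C7. Competing enolisation on the C2 side would give the wrong enol triflate or, through an oxygen-to-oxygen silyl shift in that enolate, transpose the ketol; O-acylation of the C8 enolate by the ester is a further drain if the mixture warms before triflation. Fallback, from 13 back to 17: the carbonyls are told apart by ketalisation, which only C8 can undergo. Ethylene glycol and pyridinium tosylate in hot toluene give the C8 dioxolane F3. NaBH4 in MeOH reduces the C2 ketone to the axial alcohol of the hydroxy ketal F4. Wet acetone with pyridinium tosylate frees the C8 ketone to give the hydroxy ketone F5. KN(SiMe3)2 (2.1 equiv) and the same triflimide give the hydroxy enol triflate F6, C8 now being the only ketone. MeZnCl/Pd(PPh3)4 gives the hydroxy ester F7, and LiAlH4 reduction of its ester arrives at 17.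

**Step 6.** Enolisation may go toward C1 or involve the ring ketone, and the silyl triflate may promote aldol chemistry of the new enol silane. Fallback, from 7 back to 10, makes the regiochemistry unavoidable by enolising an aldehyde that has only one α-position. Diol 7 is bis-silylated (TBSOTf, 2,6-lutidine) to the bis-silyl ether F8. The primary silyl ether is cleaved with HF·pyridine buffered with pyridine to give the primary alcohol F9. Dess–Martin oxidation gives the α-silyloxy aldehyde F10, and TBSOTf/Et3N converts F10 into 10. Any E isomer formed this way would give the axial C3 epimer in step 7, which step 8 equilibrates.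

**Step 1.** The Lewis acid may open the cyclobutane of the enone or of the adduct before or instead of allyl transfer, and the hindered β-carbon may react slowly. Fallback, from 1 back to 5: copper-mediated conjugate addition (allylmagnesium bromide, CuBr·SMe2, TMSCl, THF, −78 °C) under non-acidic conditions gives the trimethylsilyl enol ether F11. MeLi converts F11into the lithium enolate 5, which is alkylated as in step 2.

**Step 14.** Carbometalation may stall in the presence of the aluminium alkoxide, or the alkenylalane may be captured poorly by formaldehyde. Fallback, from 19 back to 21, replaces carbometalation by carbonyl olefination. Markovnikov hydration of the alkyne (Ph3PAuNTf2 cat., aqueous dioxane) gives the methyl ketone F12. Horner–Wadsworth–Emmons reaction with triethyl phosphonoacetate and NaH gives mainly the (E)-enoate F13, the minor Z isomer being removed by chromatography. iBu2AlH reduces F13 to 21.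

## Further compounds

F1 | step 7 | methyl 2-[3-(2-chloropropan-2-yl)-2-methyl-6-oxo-2-[3-(tert-butyldimethylsilyloxy)-2-oxopropyl]cyclohexyl]acetate (ring-opened tertiary chloride) | COC(=O)C[C@H]1C(=O)CC[C@H](C(C)(C)Cl)[C@@]1(C)CC(=O)CO[Si](C)(C)C(C)(C)C
F2 | step 7 | tris-silyl compound: side-arm (Z)-enediol bis-silyl ether and C7=C8 silyl enol ether of F1 | COC(=O)C[C@H]1C(O[Si](C)(C)C(C)(C)C)=CC[C@H](C(C)(C)Cl)[C@@]1(C)C/C(O[Si](C)(C)C(C)(C)C)=C/O[Si](C)(C)C(C)(C)C
F3 | step 9 | C8 ethylene ketal of 13 | COC(=O)C[C@@H]1C2(OCCO2)CC[C@@H]3C(C)(C)[C@H](O[Si](C)(C)C(C)(C)C)C(=O)C[C@@]13C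
F4 | step 9 | C8 ethylene ketal with axial C2 hydroxyl | COC(=O)C[C@@H]1C2(OCCO2)CC[C@@H]3C(C)(C)[C@H](O[Si](C)(C)C(C)(C)C)[C@H](O)C[C@@]13C
F5 | step 9 | methyl 2-hydroxy-3-(tert-butyldimethylsilyloxy)-8-oxo-13,14,15,16,17-pentanor-ent-labdan-12-oate | COC(=O)C[C@@H]1C(=O)CC[C@@H]2C(C)(C)[C@H](O[Si](C)(C)C(C)(C)C)[C@H](O)C[C@@]12C
F6 | step 9 | C8 enol triflate of F5 (C7=C8) | COC(=O)C[C@@H]1C(OS(=O)(=O)C(F)(F)F)=CC[C@@H]2C(C)(C)[C@H](O[Si](C)(C)C(C)(C)C)[C@H](O)C[C@@]12C
F7 | step 9 | methyl 2-hydroxy-3-(tert-butyldimethylsilyloxy)-13,14,15,16-tetranor-ent-labd-7-en-12-oate | COC(=O)C[C@@H]1C(C)=CC[C@@H]2C(C)(C)[C@H](O[Si](C)(C)C(C)(C)C)[C@H](O)C[C@@]12C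
F8 | step 6 | bis(tert-butyldimethylsilyl) ether of diol 7 | COC(=O)C[C@H]1C(=O)[C@H]2C[C@H](C2(C)C)[C@@]1(C)CC(O[Si](C)(C)C(C)(C)C)CO[Si](C)(C)C(C)(C)C
F9 | step 6 | methyl 2-{4-[2-(tert-butyldimethylsilyloxy)-3-hydroxypropyl]-4,6,6-trimethyl-2-oxobicyclo[3.1.1]heptan-3-yl}acetate | COC(=O)C[C@H]1C(=O)[C@H]2C[C@H](C2(C)C)[C@@]1(C)CC(O[Si](C)(C)C(C)(C)C)CO
F10 | step 6 | methyl 2-{4-[2-(tert-butyldimethylsilyloxy)-3-oxopropyl]-4,6,6-trimethyl-2-oxobicyclo[3.1.1]heptan-3-yl}acetate | COC(=O)C[C@H]1C(=O)[C@H]2C[C@H](C2(C)C)[C@@]1(C)CC(O[Si](C)(C)C(C)(C)C)C=O
F11 | step 1 | trimethylsilyl enol ether of 3 | C=CC[C@@]1(C)C=C(O[Si](C)(C)C)[C@H]2C[C@@H]1C2(C)C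
F12 | step 14 | 2-hydroxy-3-(tert-butyldimethylsilyloxy)-14,15-dinor-ent-labd-7-en-13-one (methyl ketone) | CC(=O)CC[C@@H]1C(C)=CC[C@@H]2C(C)(C)[C@H](O[Si](C)(C)C(C)(C)C)[C@H](O)C[C@@]12C
F13 | step 14 | ethyl 2-hydroxy-3-(tert-butyldimethylsilyloxy)-ent-labda-7,13E-dien-15-oate | CCOC(=O)/C=C(\C)CC[C@@H]1C(C)=CC[C@@H]2C(C)(C)[C@H](O[Si](C)(C)C(C)(C)C)[C@H](O)C[C@@]12C
A1 | alternative 1 | trans-fused enedione with C2 silyl enol ether (C6 and C9 carbonyls, C7=C8, methyls on C8 and C10, gem-dimethyl C4) | O=C1C(C)=CC(=O)[C@@H]2C(C)(C)C=C(O[Si](C)(C)C(C)(C)C)C[C@@]12C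
A2 | alternative 1 | 2-(tert-butyldimethylsilyloxy)-4-methylpenta-1,3-diene | C=C(O[Si](C)(C)C(C)(C)C)C=C(C)C
A3 | alternative 1 | 2,6-dimethyl-1,4-benzoquinone | CC1=CC(=O)C=C(C)C1=O
A4 | alternative 2 | trans-decalin with C8 ketone, C9 methyl ester and C2/C3 bis-silyl ether | COC(=O)[C@@H]1C(=O)CC[C@@H]2C(C)(C)[C@H](O[Si](C)(C)C(C)(C)C)[C@@H](O[Si](C)(C)C(C)(C)C)C[C@@]12C
A5 | alternative 2 | methyl 5-[4,5-trans-bis(tert-butyldimethylsilyloxy)-2,6,6-trimethylcyclohex-1-en-1-yl]-3-oxopentanoate | COC(=O)CC(=O)CCC1=C(C)C[C@H](O[Si](C)(C)C(C)(C)C)[C@@H](O[Si](C)(C)C(C)(C)C)C1(C)C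
A6 | alternative 2 | ketoisophorone, 2,6,6-trimethylcyclohex-2-ene-1,4-dione | CC1=CC(=O)CC(C)(C)C1=O
A7 | alternative 3 | trans-decalin 6-en-8-one with the silyl-protected side chain on C9 and C2/C3 bis-silyl ether | CC(C)(C)[Si](C)(C)OC/C=C(\C)CC[C@@H]1C(=O)C=C[C@@H]2C(C)(C)[C@H](O[Si](C)(C)C(C)(C)C)[C@@H](O[Si](C)(C)C(C)(C)C)C[C@@]12C
A8 | alternative 3 | cyclohexane keto aldehyde: C5 formyl, C10 methyl and C10 side arm bearing the C8 methyl ketone and the protected chain | CC(C)(C)[Si](C)(C)OC/C=C(\C)CC[C@H](C(C)=O)[C@]1(C)C[C@H](O[Si](C)(C)C(C)(C)C)[C@@H](O[Si](C)(C)C(C)(C)C)C(C)(C)[C@H]1C=O
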